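**Plan**

1. Each bicyclic amino alcohol unit is numbered N2, C1, C3, C4 (Me), C4a, C5, C6 (O), C7 (Me), C7a. The retrosynthesis first cuts the two C6–O ester bonds (double Mitsunobu with inversion). This gives 4,4'-dihydroxy-α-truxillic acid, which is cut at two cyclobutane bonds to p-coumaric acid, and two units of the 6-epi amino alcohol.
2. Enabling feature: in each unit the C4 methyl carbon, C4, C4a and C5 form a four-carbon path beside the C6 oxygen. Joining the methyl carbon to C5 gives a cyclobutane fused to a cyclopentanone, the intramolecular [2+2] photoadduct of a cyclopent-2-enone (C6=O, C5=C4a) and an N-allyl group hung on C7a. The unit is therefore cut at C4–C4a (and at the extra C5–CH2 bond) to a monocyclic enone.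
3. Forward order: radical conjugate addition and elimination give the cyclopentenone with its CH2N(Boc)allyl arm. The photocycloaddition closes the piperidine ring and a cyclobutane. C7 methylation and ketyl fragmentation of the strained ring (which leaves the C4 methyl) follow, then LiAlH4 gives the N-methyl amino alcohol, which esterifies both acids of the photodimer.
4. Stereochemistry: one bought centre, in (S)-4-siloxycyclopentenone, sets C7a and is then erased. C7a sets C4a and C4 in the key step, the tricycle sets C7, and the bicycle sets C6 (convex hydride attack, then Mitsunobu inversion). The cyclobutane core is set by crystal packing.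
5. Helpers: the C6 ketone serves as chromophore and then as radical trigger and ends as the ester oxygen. The extra cyclobutane bond is cleaved in step 4. The Boc carbonyl carbon ends as the N-methyl group.

Key step: step 2

Remark: ring positions of the monocyclic and tricyclic precursors are given with the numbering of the bicyclic amino alcohol; 1 and 2 are taken as purchasable.

**Route**

Step 1
Reactants: 1 (S)-4-(tert-butyldimethylsilyloxy)cyclopent-2-en-1-one; 2 N-Boc-N-allylglycine
Product: 4 tert-butyl allyl{[(1S)-4-oxocyclopent-2-en-1-yl]methyl}carbamate, via siloxy ketone 3 (not isolated)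
Conditions: Ir[dF(CF3)ppy]2(dtbbpy)PF6 (1 mol %), K2HPO4, DMF, blue LEDs, rt; then DBU, 0 °C
Reagents that add atoms: none
Why: Photoredox decarboxylative Giese addition, in which the Boc-stabilised α-amino radical from 2 should add to the enone β-carbon anti to the bulky neighbouring siloxy group (this sets C7a), after which DBU expels silanolate from the β-siloxy ketone by E1cB elimination, so that the bought centre is traded for the new one before it is erased.

Step 2
Reactants: 4 tert-butyl allyl{[(1S)-4-oxocyclopent-2-en-1-yl]methyl}carbamate
Product: 5 tert-butyl (1R,3S,6S,10S)-4-oxo-8-azatricyclo[4.3.1.0(3,10)]decane-8-carboxylate (tricyclic photoadduct; the four methine hydrogens are all cis)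
Conditions: hν (Hg lamp, borosilicate filter, λ > 300 nm), degassed CH2Cl2 (0.01 M), 0 °C
Reagents that add atoms: none
Why: Excitation of the cyclopentenone (n→π*) and intersystem crossing give the triplet enone, whose β-carbon C4a bonds to the internal carbon of the N-allyl group (future C4) in a 6-exo mode to close the piperidine ring and leave a triplet 1,4-diradical (α-keto radical at C5, primary radical at the allyl terminus), which closes the cyclobutane by radical recombination after spin inversion. The closest known reaction type is the intramolecular enone–olefin [2+2] photocycloaddition of a cyclopentenone that carries a four-atom tether with an acylated nitrogen. Three stereocentres arise under control of C7a alone: C4a because the alkene can reach only the enone face that bears the CH2N arm (cis 5/6 fusion), C5 because a cyclobutane can only be cis-fused to the five-membered ring, and C4 because the allyl terminus has to bridge to C5 on that same face, which fixes the later C4 methyl cis to C5, a relation that a plain radical 6-exo closure would leave to a chair-like transition state. The step needs straight and not crossed regiochemistry and intra- over intermolecular reaction: the four-atom tether makes the six-membered closure the only unstrained first bond, a diradical with its terminus turned away from C5 should revert to 4 and not close a trans-fused ring, and high dilution holds back enone dimerization. The Boc group removes the nitrogen lone pair as an electron-transfer quencher of the triplet, and the C6 carbonyl that serves here as chromophore is kept as the trigger for the strain-releasing cleavage in step 4.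

Step 3
Reactants: 5 tricyclic photoadduct
Product: 6 tert-butyl (1R,3S,5S,6R,10S)-5-methyl-4-oxo-8-azatricyclo[4.3.1.0(3,10)]decane-8-carboxylate
Conditions: LiN(iPr)2, THF, −78 °C; MeI, −78 to −40 °C
Reagents that add atoms: iodomethane, CI
Why: Kinetic enolate alkylation, in which the base can enolise only toward the CH2 group (the other α-carbon is a cyclobutane bridgehead) and MeI should enter from the convex face, anti to the adjacent CH2N arm and to both rings on the upper face, which sets C7 trans to C7a.

Step 4
Reactants: 6 methylated photoadduct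
Product: 7 tert-butyl (4R,4aS,7S,7aR)-4,7-dimethyl-6-oxooctahydro-2H-cyclopenta[c]pyridine-2-carboxylate
Conditions: SmI2 (2.5 equiv), t-BuOH, THF–HMPA, −78 to 0 °C; aq. NH4Cl
Reagents that add atoms: none
Why: Ketyl-initiated cyclobutylcarbinyl radical fragmentation (SmI2 cleavage of an α-keto cyclobutane), in which the exocyclic cyclobutane bond at the α-carbon overlaps with the ketyl π-system whereas the bond shared with the five-membered ring lies near its nodal plane, so that ring strain is released by cleaving the C5–CH2 bond, the primary radical is reduced and protonated to the C4 methyl group, and no stereocentre is touched.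

Step 5
Reactants: 7 bicyclic N-Boc ketone
Product: 9 6-epi-incarvilline (4R,4aS,6S,7S,7aR)-2,4,7-trimethyloctahydro-1H-cyclopenta[c]pyridin-6-ol, via N-Boc alcohol 8 (not isolated)
Conditions: LiAlH4, THF, −78 °C, then reflux; H2O/NaOH work-up
Reagents that add atoms: none
Why: Hydride reduction, in which LiAlH4 at low temperature should attack the cyclopentanone from the convex face of the cis-fused bicycle (also the side a small hydride prefers next to an α-methyl group) to give the 6S alcohol trans to the C7 methyl, and at reflux reduces the Boc carbamate through the formamide to the N-methyl group.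

Step 6
Reactants: 10 (E)-p-coumaric acid (two molecules)
Product: 11 4,4'-dihydroxy-α-truxillic acid, (1α,2α,3β,4β)-2,4-bis(4-hydroxyphenyl)cyclobutane-1,3-dicarboxylic acid (centrosymmetric, achiral)
Conditions: crystalline powder suspended in hexane, hν (Hg lamp, borosilicate filter), rt
Reagents that add atoms: none
Why: Topochemical [2+2] photodimerization, in which the α-type crystal of p-coumaric acid stacks neighbouring molecules head-to-tail across a centre of symmetry at reactive distance, so that the lattice should deliver only the centrosymmetric α-truxillic dimer with all four stereocentres fixed by the packing.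

Step 7
Reactants: 11 4,4'-dihydroxy-α-truxillic acid; 9 6-epi-incarvilline (2.1 equiv)
Product: 14 target bis-ester CNP0180864.2, via monoester 12 (not isolated), via monoester 13 (not isolated)
Conditions: PPh3, DIAD, THF, 0 °C to rt
Reagents that add atoms: none
Why: Double Mitsunobu esterification, in which the betaine deprotonates only the carboxylic acids (pKa about 4.5 against about 10 for the phenols), each carboxylate displaces the oxyphosphonium of 9 with inversion at C6 (6S to 6R), and the two diastereomeric monoesters converge on one bis-ester because the two carboxyl groups are related by the inversion centre of the core.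

**Compound list**

1 | (S)-4-(tert-butyldimethylsilyloxy)cyclopent-2-en-1-one | O=C1C=C[C@@H](O[Si](C)(C)C(C)(C)C)C1 | starting material
2 | N-Boc-N-allylglycine | C=CCN(CC(=O)O)C(=O)OC(C)(C)C | starting material
3 | tert-butyl allyl{[(1R,2S)-2-(tert-butyldimethylsilyloxy)-4-oxocyclopentyl]methyl}carbamate (trans) | O=C1C[C@H](CN(CC=C)C(=O)OC(C)(C)C)[C@@H](O[Si](C)(C)C(C)(C)C)C1 | intermediate
4 | tert-butyl allyl{[(1S)-4-oxocyclopent-2-en-1-yl]methyl}carbamate | O=C1C=C[C@@H](CN(CC=C)C(=O)OC(C)(C)C)C1 | intermediate
5 | tert-butyl (1R,3S,6S,10S)-4-oxo-8-azatricyclo[4.3.1.0(3,10)]decane-8-carboxylate | O=C1C[C@@H]2CN(C(=O)OC(C)(C)C)C[C@@H]3C[C@H]1[C@H]23 | intermediate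
6 | tert-butyl (1R,3S,5S,6R,10S)-5-methyl-4-oxo-8-azatricyclo[4.3.1.0(3,10)]decane-8-carboxylate | O=C1[C@@H](C)[C@@H]2CN(C(=O)OC(C)(C)C)C[C@@H]3C[C@H]1[C@H]23 | intermediate
7 | tert-butyl (4R,4aS,7S,7aR)-4,7-dimethyl-6-oxooctahydro-2H-cyclopenta[c]pyridine-2-carboxylate | O=C1C[C@@H]2[C@@H](CN(C(=O)OC(C)(C)C)C[C@@H]2C)[C@@H]1C | intermediate
8 | tert-butyl (4R,4aS,6S,7S,7aR)-6-hydroxy-4,7-dimethyloctahydro-2H-cyclopenta[c]pyridine-2-carboxylate | O[C@H]1C[C@@H]2[C@@H](CN(C(=O)OC(C)(C)C)C[C@@H]2C)[C@@H]1C | intermediate
9 | 6-epi-incarvilline, (4R,4aS,6S,7S,7aR)-2,4,7-trimethyloctahydro-1H-cyclopenta[c]pyridin-6-ol | O[C@H]1C[C@@H]2[C@@H](CN(C)C[C@@H]2C)[C@@H]1C | intermediate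
10 | (E)-p-coumaric acid | OC(=O)/C=C/c1ccc(O)cc1 | starting material
11 | 4,4'-dihydroxy-α-truxillic acid, (1α,2α,3β,4β)-2,4-bis(4-hydroxyphenyl)cyclobutane-1,3-dicarboxylic acid | OC(=O)[C@H]1[C@H](c2ccc(O)cc2)[C@H](C(=O)O)[C@H]1c1ccc(O)cc1 | intermediate
12 | monoester of 11 with one (4R,4aS,6R,7S,7aR)-2,4,7-trimethyloctahydro-1H-cyclopenta[c]pyridin-6-yl group at one carboxyl group | C[C@H]1[C@@H]2CN(C)C[C@H](C)[C@@H]2C[C@H]1OC(=O)[C@H]1[C@H](c2ccc(O)cc2)[C@H](C(=O)O)[C@H]1c1ccc(O)cc1 | intermediate
13 | diastereomeric monoester of 11, esterified at the other (enantiotopic) carboxyl group | C[C@H]1[C@@H]2CN(C)C[C@H](C)[C@@H]2C[C@H]1OC(=O)[C@@H]1[C@@H](c2ccc(O)cc2)[C@@H](C(=O)O)[C@@H]1c1ccc(O)cc1 | intermediate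
14 | CNP0180864.2, bis[(4R,4aS,6R,7S,7aR)-2,4,7-trimethyloctahydro-1H-cyclopenta[c]pyridin-6-yl] (1α,2α,3β,4β)-2,4-bis(4-hydroxyphenyl)cyclobutane-1,3-dicarboxylate | C[C@H]1[C@@H]2CN(C)C[C@H](C)[C@@H]2C[C@H]1OC(=O)[C@H]1[C@H](c2ccc(O)cc2)[C@H](C(=O)O[C@@H]2C[C@@H]3[C@@H](CN(C)C[C@@H]3C)[C@@H]2C)[C@H]1c1ccc(O)cc1 | target

**Count**

Total steps: 7. Longest linear sequence: 6 (steps 1 to 5, then step 7).

**Steps most likely to fail**

Step 2. The 1,4-diradical may revert without closing the four-membered ring, or close with the allyl terminus on the far side of the new ring (loss of the C4 relation). Enone dimerization at practical concentration and secondary photolysis of the cyclobutyl ketone are further risks. The fallback sets out from 1 and comes back at 7, forming the same bond by a thermal, palladium-mediated closure. N-Boc-glycine is N-alkylated as its dianion (NaH, 2,3-dibromopropene, THF) to N-Boc-N-(2-bromoallyl)glycine F1. F1 and 1 under the conditions of step 1 give, through the siloxy ketone F2, the bromoallyl enone F3. Kinetic α'-methylation (LiN(iPr)2, MeI, −78 °C) trans to the arm gives the trans-5-methyl enone F4. A reductive Heck cyclization (Pd(OAc)2, PPh3, HCO2Na, DMF, 80 °C) closes C4–C4a onto the enone β-carbon and gives the exo-methylene ketone F5. Hydrogenation (H2, Pd/C, EtOAc) from the convex face then sets C4 and gives 7.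

Step 4. The ketyl may cleave the ring-fusion bond of the cyclobutane (ring expansion to a seven-membered ketone), or the liberated ketone may be reduced further. The fallback sets out from 6 and comes back at 7 by ionic ring opening. Me3SiI (CH2Cl2, 0 °C) should deliver iodide to the unhindered cyclobutane CH2 while the ketone leaves as its silyl enol ether, so the regiochemistry rests on SN2 sterics and not on radical stability. The Boc group is lost in the same operation, and methanol work-up gives the iodomethyl amino ketone F6 (as hydroiodide). Boc2O/NaHCO3 restores the carbamate to give the N-Boc iodomethyl ketone F7, and Bu3SnH/AIBN (benzene, 80 °C) removes the iodine to give 7.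

Step 7. The activated, hindered secondary alcohol may eliminate to the cyclopentene, the reaction may stall after the first esterification, and the phenols may be O-alkylated once the carboxylic acid is used up. The fallback sets out from 11 and comes back at 14 with the phenols masked. Ac2O/pyridine (aqueous work-up hydrolyses the mixed anhydrides) gives 4,4'-diacetoxy-α-truxillic acid F8. The same Mitsunobu coupling with 9 gives the bis-ester diacetate F9. NH3 in MeOH at 0 °C cleaves only the aryl acetates and gives 14.

Further compounds
F1 | step 2 | N-Boc-N-(2-bromoallyl)glycine | C=C(Br)CN(CC(=O)O)C(=O)OC(C)(C)C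
F2 | step 2 | tert-butyl (2-bromoallyl){[(1R,2S)-2-(tert-butyldimethylsilyloxy)-4-oxocyclopentyl]methyl}carbamate (trans) | O=C1C[C@H](CN(CC(Br)=C)C(=O)OC(C)(C)C)[C@@H](O[Si](C)(C)C(C)(C)C)C1
F3 | step 2 | tert-butyl (2-bromoallyl){[(1S)-4-oxocyclopent-2-en-1-yl]methyl}carbamate | O=C1C=C[C@@H](CN(CC(Br)=C)C(=O)OC(C)(C)C)C1
F4 | step 2 | tert-butyl (2-bromoallyl){[(1R,5S)-5-methyl-4-oxocyclopent-2-en-1-yl]methyl}carbamate (trans) | O=C1C=C[C@@H](CN(CC(Br)=C)C(=O)OC(C)(C)C)[C@@H]1C
F5 | step 2 | tert-butyl 7-methyl-4-methylidene-6-oxooctahydro-2H-cyclopenta[c]pyridine-2-carboxylate (C4a, C7 and C7a arranged as in 7) | O=C1C[C@@H]2[C@@H](CN(C(=O)OC(C)(C)C)CC2=C)[C@@H]1C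
F6 | step 4 | 4-(iodomethyl)-7-methyloctahydro-6H-cyclopenta[c]pyridin-6-one (ring stereocentres arranged as in 7) | O=C1C[C@@H]2[C@@H](CNC[C@@H]2CI)[C@@H]1C
F7 | step 4 | tert-butyl 4-(iodomethyl)-7-methyl-6-oxooctahydro-2H-cyclopenta[c]pyridine-2-carboxylate (ring stereocentres arranged as in 7) | O=C1C[C@@H]2[C@@H](CN(C(=O)OC(C)(C)C)C[C@@H]2CI)[C@@H]1C
F8 | step 7 | 4,4'-diacetoxy-α-truxillic acid | OC(=O)[C@H]1[C@H](c2ccc(OC(C)=O)cc2)[C@H](C(=O)O)[C@H]1c1ccc(OC(C)=O)cc1
F9 | step 7 | bis-ester of F8 with two (4R,4aS,6R,7S,7aR)-2,4,7-trimethyloctahydro-1H-cyclopenta[c]pyridin-6-yl groups | C[C@H]1[C@@H]2CN(C)C[C@H](C)[C@@H]2C[C@H]1OC(=O)[C@H]1[C@H](c2ccc(OC(C)=O)cc2)[C@H](C(=O)O[C@@H]2C[C@@H]3[C@@H](CN(C)C[C@@H]3C)[C@@H]2C)[C@H]1c1ccc(OC(C)=O)cc1
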